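**Plan**

- Retrosynthesis: first the C3–CH2Ar' bond is cut (Ar' = 3‑hydroxy‑4,5‑dimethoxyphenyl, carried as its benzyl ether), giving the enolate of (R)‑4‑(3,4‑dimethoxybenzyl)butyrolactone 9 and benzylic bromide 13. Then the lactone O1–C5 bond of 9 is cut and C5 is joined to the benzylic carbon (C7') of the 3,4‑dimethoxybenzyl group, giving the (2‑arylcyclopropyl)acetic acid 8.
- Enabling feature: C5 (the OCH2 carbon) and C7' are 1,3‑related through C4, and C7' carries the electron‑rich 3,4‑dimethoxyphenyl ring. Tied together, C5–C4–C7' form an arylcyclopropane that is easily oxidised to a radical cation, whose C5–C7' bond the carboxylate oxygen can displace.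
- Forward order: the temporary cyclopropane is built first (asymmetric Simmons–Smith on cinnamyl alcohol 1) and the side chain is lengthened by one carbon (oxidation, Arndt–Eistert). The lactone ring then arises in a photoredox ring‑opening lactonisation that deletes the three‑membered ring and unveils the C4 benzyl group. C3 benzylation and hydrogenolysis finish the route.
- Stereochemistry: C4 comes from the ligand‑controlled cyclopropanation (the ring carbon bearing the side chain), is kept through the Wolff shift (retention) and is not a reacting centre in the key step. C3 is set by alkylation of the lactone enolate anti to the C4 benzyl group (3,4‑trans).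

Key step: step 5

Remark: the SMILES is read as the (3R,4R)‑trans lactone; the chiral dioxaborolane is assumed to show the same sense of induction with the 3,4‑dimethoxy‑substituted cinnamyl alcohol as with cinnamyl alcohol itself.

**Step 1**
Reactants: 1 (E)-3-(3,4-dimethoxyphenyl)prop-2-en-1-ol
Product: 2 [(1R,2R)-2-(3,4-dimethoxyphenyl)cyclopropyl]methanol
Conditions: Et2Zn, CH2I2, DME, (4S,5S)-2-butyl-N,N,N',N'-tetramethyl-1,3,2-dioxaborolane-4,5-dicarboxamide (1.2 equiv), CH2Cl2, -10 °C to rt; aq. NH4Cl, then aq. KOH work-up
Reagents that add atoms: diiodomethane, ICI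
Why: Asymmetric Simmons–Smith cyclopropanation in which the zinc alkoxide of the allylic alcohol is bound by the chiral dioxaborolane, so that Zn(CH2I)2 delivers CH2 to one alkene face; the concerted syn addition to the E‑alkene gives only the trans ring and should set both ring stereocentres as (1R,2R), the (4S,5S)-ligand being the mirror image of the one that leads to the (1S,2S) series.

**Step 2**
Reactants: 2 [(1R,2R)-2-(3,4-dimethoxyphenyl)cyclopropyl]methanol
Product: 4 (1R,2R)-2-(3,4-dimethoxyphenyl)cyclopropane-1-carboxylic acid, via aldehyde 3 (not isolated)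
Conditions: TEMPO (2,2,6,6-tetramethylpiperidin-1-oxyl, 20 mol %), PhI(OAc)2 (2.2 equiv), MeCN/H2O 1:1, rt
Reagents that add atoms: water, O
Why: Nitroxyl‑catalysed (oxoammonium) oxidation of the primary alcohol through aldehyde 3 and its hydrate to the acid under near‑neutral conditions, which should leave the arylcyclopropane and both stereocentres untouched.

**Step 3**
Reactants: 4 (1R,2R)-2-(3,4-dimethoxyphenyl)cyclopropane-1-carboxylic acid
Product: 6 2-diazo-1-[(1R,2R)-2-(3,4-dimethoxyphenyl)cyclopropyl]ethan-1-one, via mixed anhydride 5 (not isolated)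
Conditions: i-BuOCOCl, Et3N, THF, -15 °C; then CH2N2, Et2O, 0 °C to rt
Reagents that add atoms: diazomethane, C=[N+]=[N-]
Why: First half of the Arndt–Eistert homologation: diazomethane is acylated at the cyclopropyl acyl carbon of the mixed carbonic anhydride to give the α‑diazoketone, under mild non‑acidic conditions that should not open the donor‑substituted ring.

**Step 4**
Reactants: 6 2-diazo-1-[(1R,2R)-2-(3,4-dimethoxyphenyl)cyclopropyl]ethan-1-one
Product: 8 2-[(1S,2R)-2-(3,4-dimethoxyphenyl)cyclopropyl]acetic acid, via ketene 7 (not isolated)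
Conditions: PhCO2Ag (10 mol %), Et3N, THF/H2O 9:1, rt, dark; citric acid work-up
Reagents that add atoms: water, O
Why: Silver‑catalysed Wolff rearrangement: loss of N2 with 1,2‑shift of the cyclopropyl carbon, which migrates with retention of configuration, gives ketene 7 that water traps as the homologated acid (the descriptor at the side‑chain carbon changes from R to S only through the priority rules).

**Step 5**
Reactants: 8 2-[(1S,2R)-2-(3,4-dimethoxyphenyl)cyclopropyl]acetic acid
Product: 9 (4R)-4-(3,4-dimethoxybenzyl)dihydrofuran-2(3H)-one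
Conditions: 9-mesityl-10-methylacridinium tetrafluoroborate (5 mol %), (PhS)2 (20 mol %), 2,6-lutidine (20 mol %), ClCH2CH2Cl (0.02 M), 450 nm LEDs, rt, Ar
Reagents that add atoms: none
Why: Proposed new method: the excited acridinium should oxidise the 3,4‑dimethoxyphenylcyclopropane, the most easily oxidised site of 8, to its radical cation, in which the two ring bonds to the aryl‑bearing carbon are weakened; the carboxylate (lutidine as proton shuttle) then attacks the unsubstituted ring CH2 from the back of the CH2–CHAr bond in a three‑electron SN2 displacement, which forms the O–CH2 bond and leaves a benzylic radical that takes a hydrogen atom from PhSH, the thiyl radical reoxidising the acridinyl radical to close the cycle. The closest known reaction types are the acridinium/thiol photoredox anti‑Markovnikov hydrolactonisation of alkenoic acids and the intermolecular nucleophilic 1,3‑hydrofunctionalisation of arylcyclopropane radical cations. The γ‑lactone closes as a five‑membered ring by attack at a carbon of the three‑membered ring with the departing benzylic carbon outside the new ring (5‑exo‑tet with respect to the breaking bond; both the side‑chain carbon and the CH2 of the cyclopropane become lactone atoms, the 5‑endo mode of small‑ring opening). No stereocentre is formed: C4 of the lactone is the side‑chain‑bearing ring carbon, which is not a reacting centre and keeps its configuration, while the aryl‑bearing stereocentre is erased to CH2, so that a cis‑cyclopropane of the same configuration at that carbon would converge on the same lactone. The selectivity needed is regiochemical, attack at the ring CH2 and not at the substituted ring carbon or the benzylic carbon, and the tether secures it, because closure at the substituted carbon would need a strained four‑membered transition state to a β‑lactone and attack at the benzylic carbon would leave an unstabilised primary radical. The step is a redox‑neutral isomerisation, and the alkylveratrole ring of the product no longer carries a cleavable bond.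

**Step 6**
Reactants: 10 3-hydroxy-4,5-dimethoxybenzaldehyde
Product: 11 3-(benzyloxy)-4,5-dimethoxybenzaldehyde
Conditions: BnBr, K2CO3, DMF, rt
Reagents that add atoms: benzyl bromide, BrCc1ccccc1
Why: Williamson ether synthesis on the phenoxide protects the phenol as a benzyl ether that survives hydride, PBr3 and the amide base and is removed by hydrogenolysis at the end.

**Step 7**
Reactants: 11 3-(benzyloxy)-4,5-dimethoxybenzaldehyde
Product: 12 [3-(benzyloxy)-4,5-dimethoxyphenyl]methanol
Conditions: NaBH4, MeOH, 0 °C
Reagents that add atoms: none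
Why: Borohydride reduction of the aryl aldehyde to the benzylic alcohol, with no other reducible group present.

**Step 8**
Reactants: 12 [3-(benzyloxy)-4,5-dimethoxyphenyl]methanol
Product: 13 1-(benzyloxy)-5-(bromomethyl)-2,3-dimethoxybenzene
Conditions: PBr3, CH2Cl2, 0 °C
Reagents that add atoms: phosphorus tribromide, BrP(Br)Br
Why: Bromination of the benzylic alcohol by SN2 displacement of its phosphite ester; the bromide should be used promptly because it is an electron‑rich benzylic halide.

**Step 9**
Reactants: 9 (4R)-4-(3,4-dimethoxybenzyl)dihydrofuran-2(3H)-one; 13 1-(benzyloxy)-5-(bromomethyl)-2,3-dimethoxybenzene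
Product: 15 (3R,4R)-3-[3-(benzyloxy)-4,5-dimethoxybenzyl]-4-(3,4-dimethoxybenzyl)dihydrofuran-2(3H)-one, via lithium enolate 14 (not isolated)
Conditions: LiN(SiMe3)2 (1.05 equiv), THF, -78 °C; then 13, DMPU, -78 to -30 °C
Reagents that add atoms: none
Why: Lactone enolate alkylation (SN2 on a benzylic bromide): the lithium enolate 14 is attacked on the face anti to the C4 benzyl group, which should set C3 as R (3,4‑trans), the usual outcome for β‑benzylbutyrolactone enolates.

**Step 10**
Reactants: 15 (3R,4R)-3-[3-(benzyloxy)-4,5-dimethoxybenzyl]-4-(3,4-dimethoxybenzyl)dihydrofuran-2(3H)-one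
Product: 16 (3R,4R)-4-(3,4-dimethoxybenzyl)-3-(3-hydroxy-4,5-dimethoxybenzyl)dihydrofuran-2(3H)-one
Conditions: H2 (1 atm), 10 % Pd/C, EtOAc, rt
Reagents that add atoms: none
Why: Catalytic hydrogenolysis of the benzyl aryl ether frees the phenol under neutral conditions that should leave the lactone, the methyl ethers and both stereocentres unchanged.

**Compound list**

1 | (E)-3-(3,4-dimethoxyphenyl)prop-2-en-1-ol | COc1ccc(/C=C/CO)cc1OC | starting material
2 | [(1R,2R)-2-(3,4-dimethoxyphenyl)cyclopropyl]methanol | OC[C@@H]1C[C@H]1c1ccc(OC)c(OC)c1 | intermediate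
3 | (1R,2R)-2-(3,4-dimethoxyphenyl)cyclopropane-1-carbaldehyde | O=C[C@@H]1C[C@H]1c1ccc(OC)c(OC)c1 | intermediate
4 | (1R,2R)-2-(3,4-dimethoxyphenyl)cyclopropane-1-carboxylic acid | OC(=O)[C@@H]1C[C@H]1c1ccc(OC)c(OC)c1 | intermediate
5 | isobutyl carbonic (1R,2R)-2-(3,4-dimethoxyphenyl)cyclopropane-1-carboxylic anhydride | CC(C)COC(=O)OC(=O)[C@@H]1C[C@H]1c1ccc(OC)c(OC)c1 | intermediate
6 | 2-diazo-1-[(1R,2R)-2-(3,4-dimethoxyphenyl)cyclopropyl]ethan-1-one | [N-]=[N+]=CC(=O)[C@@H]1C[C@H]1c1ccc(OC)c(OC)c1 | intermediate
7 | 2-[(1R,2R)-2-(3,4-dimethoxyphenyl)cyclopropyl]ethen-1-one (ketene) | O=C=C[C@@H]1C[C@H]1c1ccc(OC)c(OC)c1 | intermediate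
8 | 2-[(1S,2R)-2-(3,4-dimethoxyphenyl)cyclopropyl]acetic acid | OC(=O)C[C@@H]1C[C@H]1c1ccc(OC)c(OC)c1 | intermediate
9 | (4R)-4-(3,4-dimethoxybenzyl)dihydrofuran-2(3H)-one | COc1ccc(C[C@H]2COC(=O)C2)cc1OC | intermediate
10 | 3-hydroxy-4,5-dimethoxybenzaldehyde | COc1cc(C=O)cc(O)c1OC | starting material
11 | 3-(benzyloxy)-4,5-dimethoxybenzaldehyde | COc1cc(C=O)cc(OCc2ccccc2)c1OC | intermediate
12 | [3-(benzyloxy)-4,5-dimethoxyphenyl]methanol | COc1cc(CO)cc(OCc2ccccc2)c1OC | intermediate
13 | 1-(benzyloxy)-5-(bromomethyl)-2,3-dimethoxybenzene | COc1cc(CBr)cc(OCc2ccccc2)c1OC | intermediate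
14 | lithium (4R)-4-(3,4-dimethoxybenzyl)-4,5-dihydrofuran-2-olate (lithium enolate of 9) | COc1ccc(C[C@H]2COC([O-])=C2)cc1OC.[Li+] | intermediate
15 | (3R,4R)-3-[3-(benzyloxy)-4,5-dimethoxybenzyl]-4-(3,4-dimethoxybenzyl)dihydrofuran-2(3H)-one | COc1ccc(C[C@H]2COC(=O)[C@@H]2Cc2cc(OCc3ccccc3)c(OC)c(OC)c2)cc1OC | intermediate
16 | (3R,4R)-4-(3,4-dimethoxybenzyl)-3-(3-hydroxy-4,5-dimethoxybenzyl)dihydrofuran-2(3H)-one | COc1ccc(C[C@H]2COC(=O)[C@@H]2Cc2cc(O)c(OC)c(OC)c2)cc1OC | target

**Step count and risks**

Total step count: 10. Longest linear sequence: 7 (steps 1, 2, 3, 4, 5, 9, 10).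

Steps most likely to fail:

1. Step 5 (proposed new method). The radical cation may hand the electron back to the reduced catalyst faster than the ring opens, because the charge rests largely on the dimethoxyarene. Other possible failures are capture at the substituted ring carbon by a second molecule (oligoester formation), oxidative decarboxylation of the carboxylate, and proton‑promoted Markovnikov ring opening. The fallback uses known chemistry and moves the ring‑forming bond to C3–C4. It sets out from 1: hydrogenation of the alkene (H2, Pd/C, EtOAc) should give 3-(3,4-dimethoxyphenyl)propan-1-ol F1. Acylation with glyoxylic acid chloride p‑toluenesulfonylhydrazone (PhNMe2, then Et3N, CH2Cl2, 0 °C) should give 3-(3,4-dimethoxyphenyl)propyl 2-diazoacetate F2. Enantioselective intramolecular carbene C–H insertion at the homobenzylic CH2 then closes the lactone and comes back to the route at 9. The catalyst is the chiral dirhodium carboxamidate Rh2(MPPIM)4 (MPPIM = methyl 2-oxo-1-(3-phenylpropanoyl)imidazolidine-4-carboxylate) in refluxing CH2Cl2, in the enantiomeric form that leads to the (R)-lactone.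

2. Step 4. The silver carbenoid of the donor‑arylcyclopropyl diazoketone may open the ring or insert instead of undergoing the 1,2‑shift, and the cyclopropane may open on acidic work‑up. The fallback replaces the Wolff shift by a Wittig one‑carbon homologation and sets out from 2. Dess–Martin periodinane (CH2Cl2, NaHCO3) should give aldehyde 3, isolated this time. Wittig reaction with Ph3P=CHOMe (from Ph3PCH2OMe chloride and KN(SiMe3)2, THF, 0 °C) should give 4-[(1R,2R)-2-(2-methoxyethenyl)cyclopropyl]-1,2-dimethoxybenzene F3 as an E/Z mixture. Mild hydrolysis of the enol ether (1 M HCl, THF, 0 °C) should give 2-[(1S,2R)-2-(3,4-dimethoxyphenyl)cyclopropyl]acetaldehyde F4. Pinnick oxidation (NaClO2, NaH2PO4, 2-methyl-2-butene, t-BuOH/H2O) comes back to the route at 8.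

3. Step 9. Proton transfer between product and enolate may lead to double alkylation and erosion of the trans selectivity, and the electron‑rich benzylic bromide may decompose before it is consumed. The fallback replaces alkylation by aldol addition and sets out from 9 and 11. Enolate 14 (LiN(SiMe3)2, THF, -78 °C) adds to aldehyde 11 anti to the C4 benzyl group and should give (3S,4R)-3-{[3-(benzyloxy)-4,5-dimethoxyphenyl](hydroxy)methyl}-4-(3,4-dimethoxybenzyl)dihydrofuran-2(3H)-one F5 as a mixture of carbinol epimers. Hydrogenolysis (H2, Pd/C, AcOH, cat. HClO4) removes the benzylic hydroxyl and the benzyl ether in one operation and comes back to the route at 16.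

**Further compounds**

F1 | step 5 | 3-(3,4-dimethoxyphenyl)propan-1-ol | COc1ccc(CCCO)cc1OC
F2 | step 5 | 3-(3,4-dimethoxyphenyl)propyl 2-diazoacetate | COc1ccc(CCCOC(=O)C=[N+]=[N-])cc1OC
F3 | step 4 | 4-[(1R,2R)-2-(2-methoxyethenyl)cyclopropyl]-1,2-dimethoxybenzene (E/Z mixture) | COC=C[C@@H]1C[C@H]1c1ccc(OC)c(OC)c1
F4 | step 4 | 2-[(1S,2R)-2-(3,4-dimethoxyphenyl)cyclopropyl]acetaldehyde | O=CC[C@@H]1C[C@H]1c1ccc(OC)c(OC)c1
F5 | step 9 | (3S,4R)-3-{[3-(benzyloxy)-4,5-dimethoxyphenyl](hydroxy)methyl}-4-(3,4-dimethoxybenzyl)dihydrofuran-2(3H)-one (both carbinol epimers) | COc1ccc(C[C@H]2COC(=O)[C@@H]2C(O)c2cc(OCc3ccccc3)c(OC)c(OC)c2)cc1OC
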